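**Retrosynthetic overview**

1. Locants are those of 3,4-dihydronaphthalene-2-carbaldehyde (C1 = ring CH=, C2 = C–CHO, C3 = CH–CH2OH, C4 = CH–aryl). Target 14 is dialdehyde 13 with only its saturated 3-formyl group reduced (last step).
2. Dialdehyde 13 is cut into lactol 8 and succinaldehyde 10, joined in one amine-catalysed operation: enamine 1,6-addition to a p-quinone methide (C3–C4), then intramolecular aldol condensation (C1=C2), which closes the carbocycle C1–C2–C3–C4–C4a–C8a.
3. Enabling feature: the free 4-OH of the pendant ring is para to C4, so C4 can be the exocyclic carbon of a p-quinone methide. C1 is a formyl carbon on the benzo ring ortho to C4. C2 carries CHO and C3 a reduced formyl group, so C2/C3 are the two α-carbons of C2-symmetric succinaldehyde.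
4. Lactol 8 stores the quinone methide and the aryl aldehyde together in a temporary 1,3-dihydroisobenzofuran ring. It comes from the aryllithium of 2-bromo-4,5-dimethoxybenzaldehyde (aldehyde masked in situ) and O-silyl vanillin.
5. Ring order: temporary lactol ring (step 2), then the dihydronaphthalene ring (step 5). Both stereocentres arise in step 5 from a racemic precursor that is a mixture of epimers.

Key step: step 5

Remark: succinaldehyde does not keep and is therefore made fresh (step 4). Compounds 7 and 8 are used as racemic mixtures of lactol epimers on purpose, because all their stereo-elements are erased in step 5.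

**Step 1**
Reactants: 1 vanillin (4-hydroxy-3-methoxybenzaldehyde)
Product: 2 4-[(tert-butyldimethylsilyl)oxy]-3-methoxybenzaldehyde
Conditions: TBSCl, imidazole, DMF, rt
Reagents that add atoms: tert-butyldimethylsilyl chloride, CC(C)(C)[Si](C)(C)Cl
Why: Standard imidazole-promoted O-silylation removes the acidic phenol proton that would quench the organolithium of step 2.

**Step 2**
Reactants: 3 2-bromo-4,5-dimethoxybenzaldehyde; 2 4-[(tert-butyldimethylsilyl)oxy]-3-methoxybenzaldehyde
Product: 7 3-{4-[(tert-butyldimethylsilyl)oxy]-3-methoxyphenyl}-5,6-dimethoxy-1,3-dihydro-2-benzofuran-1-ol (racemic lactol; both epimers), via lithium amino alkoxide 4 (not isolated), via aryllithium 5 (not isolated), via dilithium adduct 6 (not isolated)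
Conditions: LiN(Me)CH2CH2NMe2 (from the amine and n-BuLi), THF, −20 °C; n-BuLi, −78 °C; then 2, −78 → 0 °C; aq NH4Cl
Reagents that add atoms: none
Why: The lithium amide masks the aldehyde of 3 as an α-amino alkoxide (in situ protection), bromine–lithium exchange gives the aryllithium, its 1,2-addition to 2 forms the diaryl carbinol, and on aqueous work-up the released aldehyde is trapped by the new hydroxyl as the five-membered lactol, whose two centres need no control.

**Step 3**
Reactants: 7 silyl-protected lactol
Product: 8 3-(4-hydroxy-3-methoxyphenyl)-5,6-dimethoxy-1,3-dihydro-2-benzofuran-1-ol (racemic lactol; both epimers)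
Conditions: TBAF, AcOH, THF, 0 °C
Reagents that add atoms: none
Why: Fluoride cleaves the aryl silyl ether (desilylation) while acetic acid keeps the medium non-basic, so that the freed p-hydroxybenzylic lactol is not driven to the quinone methide before step 5.

**Step 4**
Reactants: 9 2,5-dimethoxytetrahydrofuran
Product: 10 succinaldehyde (butanedial)
Conditions: H2O, 90 °C; then distillation (toluene azeotrope), used at once
Reagents that add atoms: water, O
Why: Hydrolysis of the cyclic bis-acetal in hot water should give the dialdehyde, which is distilled and used immediately because it oligomerises on standing.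

**Step 5**
Reactants: 8 phenol lactol; 10 succinaldehyde
Product: 13 (3R,4S)-4-(4-hydroxy-3-methoxyphenyl)-6,7-dimethoxy-3,4-dihydronaphthalene-2,3-dicarbaldehyde, via quinone methide aldehyde 11 (not isolated), via trialdehyde adduct 12 (not isolated)
Conditions: (R)-2-[diphenyl(trimethylsilyloxy)methyl]pyrrolidine (20 mol %), 4-nitrobenzoic acid (40 mol %), 10 (3 equiv), CHCl3, rt, Ar; short silica filtration, taken on at once
Reagents that add atoms: none
Why: Proposed new method: acid-assisted heterolysis of the diaryl-carbon–oxygen bond of lactol 8, pushed by the para-hydroxyl, should release the p-quinone methide and the ortho aryl aldehyde of 11 at once; the enamine of succinaldehyde then adds through its α-carbon 1,6 to the methide carbon (C3–C4, with rearomatisation to the phenol), and the enamine formed on the unbranched CH2CHO arm of 12 attacks the ortho formyl group and dehydrates through the iminium ion to the conjugated enal (C1=C2), the closest known reaction types being the aminocatalytic 1,6-addition of aldehydes to p-quinone methides, the amine/acid-catalysed SN1-type α-alkylation of aldehydes with stabilised benzhydrols, and amine-catalysed conjugate-addition/aldol-condensation annulations onto 2-formylaryl partners. The one new ring closes by a 6-(enolexo)-exo-trig aldol addition that dehydration makes irreversible. C3 is set by the catalyst, whose diphenyl(silyloxy)methyl group shields one face of the E-enamine so that the (R)-amine should give the 3R centre (S in open-chain 12); C4 is set by relative topicity in an open synclinal transition state with the quinoid ring over the enamine and the formyl-bearing aryl group turned away, the like-approach known for enamine additions to nitroalkenes, which corresponds to 4S and the trans ring. The racemic lactol epimers of 8 and both geometric isomers of 11 should converge on one stereoisomer because every stereo-element of 8 is erased in the planar quinone methide. The step needs site selectivity among the aldol reactions open to 12, secured because only the CH2CHO enamine reaches the ortho aldehyde through a six-membered closure that can dehydrate, and between the two α-carbons of the dialdehyde, which are equivalent by symmetry. It also needs quinone-methide formation to outrun ionisation at the hemiacetal carbon, which the para-hydroxyl push and the weak acid are chosen to favour.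

**Step 6**
Reactants: 13 dialdehyde
Product: 14 (3R,4S)-4-(4-hydroxy-3-methoxyphenyl)-3-(hydroxymethyl)-6,7-dimethoxy-3,4-dihydronaphthalene-2-carbaldehyde (target)
Conditions: NaBH4 (0.3 equiv), EtOH/CH2Cl2 (3:7), −78 °C; aq NH4Cl
Reagents that add atoms: none
Why: Chemoselective borohydride reduction should take the saturated 3-formyl group much faster than the 2-formyl group, which is deactivated by conjugation with the alkene and the 6-methoxy-substituted benzo ring, and at −78 °C the C3 centre is not epimerised and becomes fixed once its formyl group is CH2OH.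

**Compound list**

1 | vanillin (4-hydroxy-3-methoxybenzaldehyde) | COc1cc(C=O)ccc1O | starting material
2 | 4-[(tert-butyldimethylsilyl)oxy]-3-methoxybenzaldehyde | COc1cc(C=O)ccc1O[Si](C)(C)C(C)(C)C | intermediate
3 | 2-bromo-4,5-dimethoxybenzaldehyde | COc1cc(Br)c(C=O)cc1OC | starting material
4 | lithium (2-bromo-4,5-dimethoxyphenyl){[2-(dimethylamino)ethyl](methyl)amino}methanolate (not isolated) | [Li+].[O-]C(N(C)CCN(C)C)c1cc(OC)c(OC)cc1Br | intermediate
5 | aryllithium from 4 by bromine–lithium exchange (not isolated) | [Li+].[O-]C(N(C)CCN(C)C)c1cc(OC)c(OC)cc1[Li] | intermediate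
6 | dilithium adduct of 5 with 2, racemic (not isolated) | [Li+].[Li+].[O-]C(N(C)CCN(C)C)c1cc(OC)c(OC)cc1C([O-])c1ccc(O[Si](C)(C)C(C)(C)C)c(OC)c1 | intermediate
7 | 3-{4-[(tert-butyldimethylsilyl)oxy]-3-methoxyphenyl}-5,6-dimethoxy-1,3-dihydro-2-benzofuran-1-ol, racemic, both lactol epimers | COc1cc(C2OC(O)c3cc(OC)c(OC)cc23)ccc1O[Si](C)(C)C(C)(C)C | intermediate
8 | 3-(4-hydroxy-3-methoxyphenyl)-5,6-dimethoxy-1,3-dihydro-2-benzofuran-1-ol, racemic, both lactol epimers | COc1cc(C2OC(O)c3cc(OC)c(OC)cc23)ccc1O | intermediate
9 | 2,5-dimethoxytetrahydrofuran (cis/trans mixture) | COC1CCC(OC)O1 | starting material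
10 | succinaldehyde (butanedial) | O=CCCC=O | intermediate
11 | 4,5-dimethoxy-2-[(3-methoxy-4-oxocyclohexa-2,5-dien-1-ylidene)methyl]benzaldehyde, E/Z mixture (not isolated) | COC1=CC(=Cc2cc(OC)c(OC)cc2C=O)C=CC1=O | intermediate
12 | (2S)-2-[(S)-(2-formyl-4,5-dimethoxyphenyl)(4-hydroxy-3-methoxyphenyl)methyl]butanedial (not isolated) | COc1cc([C@@H](c2cc(OC)c(OC)cc2C=O)[C@H](CC=O)C=O)ccc1O | intermediate
13 | (3R,4S)-4-(4-hydroxy-3-methoxyphenyl)-6,7-dimethoxy-3,4-dihydronaphthalene-2,3-dicarbaldehyde | COc1cc([C@H]2c3cc(OC)c(OC)cc3C=C(C=O)[C@@H]2C=O)ccc1O | intermediate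
14 | (3R,4S)-4-(4-hydroxy-3-methoxyphenyl)-3-(hydroxymethyl)-6,7-dimethoxy-3,4-dihydronaphthalene-2-carbaldehyde | COc1cc([C@H]2c3cc(OC)c(OC)cc3C=C(C=O)[C@@H]2CO)ccc1O | target

**Step count and risks**

Total steps: 6. Longest linear sequence: 5 (steps 1, 2, 3, 5, 6).

Steps most likely to fail:

1. Step 5 (proposed new method). Three processes may spoil it:
   - the lactol may ionise at its hemiacetal carbon and lose the benzylic proton, drifting toward an isobenzofuran instead of opening to the quinone methide;
   - the dialdehyde may self-condense;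
   - the facial selectivity at the methide carbon (C4) may be poor, or C3 of 13 may epimerise before reduction.

   Fallback, by known chemistry only, sets out from 2 and 3 and comes back at 14. It builds both centres under auxiliary control and closes the same C1=C2 bond by a plain aldol condensation.
   - Aldehyde 3 with ethylene glycol and TsOH (toluene, water removal) should give 2-(2-bromo-4,5-dimethoxyphenyl)-1,3-dioxolane F1.
   - Horner–Wadsworth–Emmons reaction of 2 with diethyl {2-oxo-2-[(4S)-2-oxo-4-phenyl-1,3-oxazolidin-3-yl]ethyl}phosphonate (LiCl, iPr2NEt, MeCN) should give the (E)-enoyl imide F2. The phosphonate is made by an Arbuzov reaction from the N-bromoacetyl oxazolidinone.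
   - The Grignard reagent of F1 (Mg, THF) with CuBr·SMe2 should add to F2 anti to the 4-phenyl group of the chelated syn-s-cis conformer, giving the (3S)-3,3-diarylpropanoyl imide F3.
   - Evans alkylation of its sodium Z-enolate (NaHMDS, allyl iodide, THF, −78 °C) should give the (2S,3S)-2-allyl imide F4.
   - LiBH4 (THF, H2O) removes the auxiliary reductively to the primary alcohol F5.
   - Lemieux–Johnson oxidation (OsO4 cat., NaIO4, 2,6-lutidine, dioxane/H2O) cleaves the terminal alkene to the hydroxy aldehyde F6, expected to rest as its five-membered lactol.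
   - 1 M HCl/THF frees the aryl aldehyde, and pyrrolidine/AcOH (toluene, 40 °C) then effects the intramolecular aldol condensation to the silyl ether of the target F7.
   - TBAF/AcOH (THF, 0 °C) gives 14, so steps 5 and 6 are both bypassed.

2. Step 6. The hydride may also attack the conjugated formyl group, or attack it first, so that diol or the regioisomeric hydroxy aldehyde forms. Fallback sets out from 13 and comes back at 14. It replaces selective reduction by exhaustive reduction and selective re-oxidation. Luche reduction (NaBH4, CeCl3·7H2O, MeOH, −20 °C) should take both formyl groups to the diol [(3R,4S)-4-(4-hydroxy-3-methoxyphenyl)-3-(hydroxymethyl)-6,7-dimethoxy-3,4-dihydronaphthalen-2-yl]methanol F8. MnO2 (CH2Cl2, rt) should then oxidise only the allylic, styrene-conjugated primary alcohol back to the enal, leaving the saturated CH2OH untouched.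

3. Step 2. In situ masking or the bromine–lithium exchange may be incomplete, so that butyllithium adds to a free aldehyde or the aryllithium is protonated before it meets 2. Fallback sets out from 3 and comes back at 7. It uses an isolated acetal instead of the in situ amino alkoxide. Aldehyde 3 with HC(OMe)3 and catalytic TsOH in MeOH should give 1-bromo-2-(dimethoxymethyl)-4,5-dimethoxybenzene F9. n-BuLi (THF, −78 °C) followed by 2 should give the hydroxy acetal {4-[(tert-butyldimethylsilyl)oxy]-3-methoxyphenyl}[2-(dimethoxymethyl)-4,5-dimethoxyphenyl]methanol F10. Brief treatment with 1 M HCl/THF at 0 °C should hydrolyse the acetal and close the lactol 7.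

**Further compounds**

F1 | step 5 | 2-(2-bromo-4,5-dimethoxyphenyl)-1,3-dioxolane | COc1cc(Br)c(C2OCCO2)cc1OC
F2 | step 5 | (4S)-3-[(2E)-3-{4-[(tert-butyldimethylsilyl)oxy]-3-methoxyphenyl}prop-2-enoyl]-4-phenyl-1,3-oxazolidin-2-one | COc1cc(/C=C/C(=O)N2[C@@H](c3ccccc3)COC2=O)ccc1O[Si](C)(C)C(C)(C)C
F3 | step 5 | (4S)-3-[(3S)-3-{4-[(tert-butyldimethylsilyl)oxy]-3-methoxyphenyl}-3-[2-(1,3-dioxolan-2-yl)-4,5-dimethoxyphenyl]propanoyl]-4-phenyl-1,3-oxazolidin-2-one | COc1cc([C@@H](c2cc(OC)c(OC)cc2C2OCCO2)CC(=O)N2[C@@H](c3ccccc3)COC2=O)ccc1O[Si](C)(C)C(C)(C)C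
F4 | step 5 | (4S)-3-[(2S,3S)-3-{4-[(tert-butyldimethylsilyl)oxy]-3-methoxyphenyl}-3-[2-(1,3-dioxolan-2-yl)-4,5-dimethoxyphenyl]-2-(prop-2-en-1-yl)propanoyl]-4-phenyl-1,3-oxazolidin-2-one | COc1cc([C@@H](c2cc(OC)c(OC)cc2C2OCCO2)[C@H](CC=C)C(=O)N2[C@@H](c3ccccc3)COC2=O)ccc1O[Si](C)(C)C(C)(C)C
F5 | step 5 | (2S)-2-[(S)-{4-[(tert-butyldimethylsilyl)oxy]-3-methoxyphenyl}[2-(1,3-dioxolan-2-yl)-4,5-dimethoxyphenyl]methyl]pent-4-en-1-ol | COc1cc([C@@H](c2cc(OC)c(OC)cc2C2OCCO2)[C@H](CC=C)CO)ccc1O[Si](C)(C)C(C)(C)C
F6 | step 5 | (3S,4S)-4-{4-[(tert-butyldimethylsilyl)oxy]-3-methoxyphenyl}-4-[2-(1,3-dioxolan-2-yl)-4,5-dimethoxyphenyl]-3-(hydroxymethyl)butanal (open form of the lactol) | COc1cc([C@@H](c2cc(OC)c(OC)cc2C2OCCO2)[C@H](CC=O)CO)ccc1O[Si](C)(C)C(C)(C)C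
F7 | step 5 | (3R,4S)-4-{4-[(tert-butyldimethylsilyl)oxy]-3-methoxyphenyl}-3-(hydroxymethyl)-6,7-dimethoxy-3,4-dihydronaphthalene-2-carbaldehyde | COc1cc([C@H]2c3cc(OC)c(OC)cc3C=C(C=O)[C@@H]2CO)ccc1O[Si](C)(C)C(C)(C)C
F8 | step 6 | [(3R,4S)-4-(4-hydroxy-3-methoxyphenyl)-3-(hydroxymethyl)-6,7-dimethoxy-3,4-dihydronaphthalen-2-yl]methanol | COc1cc([C@H]2c3cc(OC)c(OC)cc3C=C(CO)[C@@H]2CO)ccc1O
F9 | step 2 | 1-bromo-2-(dimethoxymethyl)-4,5-dimethoxybenzene | COc1cc(Br)c(C(OC)OC)cc1OC
F10 | step 2 | {4-[(tert-butyldimethylsilyl)oxy]-3-methoxyphenyl}[2-(dimethoxymethyl)-4,5-dimethoxyphenyl]methanol (racemic) | COc1cc(C(O)c2cc(OC)c(OC)cc2C(OC)OC)ccc1O[Si](C)(C)C(C)(C)C
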